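**Strategy.** The dihydrobenzofuran is disconnected at C3–C3a: C3, its hydroxymethyl carbon and ring C carbon C3a correspond to C3, the carbonyl carbon C4 and C4a of a (2S)-flavanone. One trivalent-iodine 1,2-shift of the ring C carbon contracts the pyranone to the furan, makes the C3–C3a bond, sets C3 trans to the C2 aryl group and turns the old carbonyl into the C3 ester. The precursor is a 6-bromo-8-methoxyflavanone carrying a pivaloylated guaiacyl ring at C2. Its bromide later becomes the benzylic arm of an (R)-butyrolactone, which is alkylated trans with a separately built anti-diol benzyl bromide before global desilylation.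

Key step: step 6

Abbreviations: TBS = tert-butyldimethylsilyl, TIPS = triisopropylsilyl (TBSO, TIPSO = the silyloxy groups), Piv = pivaloyl, t-BuPyOx = 4-tert-butyl-2-(pyridin-2-yl)-4,5-dihydrooxazole, dba = dibenzylideneacetone.

Assumption 1: the sense of induction of the t-BuPyOx ligand is carried over from cyclic enones, so the (R)-ligand is expected to give the (2S)-flavanone; if the sense is opposite, the (S)-ligand is used.

Assumption 2: the magnesium-catalysed aldol is taken to run through the chelated (Z)-enolate with attack anti to the auxiliary benzyl group, the same facial sense as alkylations of these imides.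

**Route**

Step 1
Reactants: 1 1-(2-hydroxy-3-methoxyphenyl)ethan-1-one
Product: 2 1-(5-bromo-2-hydroxy-3-methoxyphenyl)ethan-1-one
Conditions: NBS, MeCN, 0 °C to rt
Reagents that add atoms: N-bromosuccinimide, O=C1CCC(=O)N1Br
Why: Electrophilic aromatic bromination should go para to the phenolic OH, the one position that is also meta to the acetyl group.

Step 2
Reactants: 2 1-(5-bromo-2-hydroxy-3-methoxyphenyl)ethan-1-one; 3 N,N-dimethylformamide dimethyl acetal
Product: 5 6-bromo-8-methoxy-4H-chromen-4-one, via enaminone 4 (not isolated)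
Conditions: 3, toluene, 100 °C; then conc. HCl, CH2Cl2, rt
Reagents that add atoms: none
Why: Condensation of the methyl ketone with the amide acetal gives the enaminone, and acid then drives intramolecular oxa-Michael addition of the phenol with loss of dimethylamine (enaminone route to chromones).

Step 3
Reactants: 6 2-methoxy-4-(4,4,5,5-tetramethyl-1,3,2-dioxaborolan-2-yl)phenol
Product: 7 2-methoxy-4-(4,4,5,5-tetramethyl-1,3,2-dioxaborolan-2-yl)phenyl pivalate
Conditions: PivCl, Et3N, DMAP (cat.), CH2Cl2, 0 °C to rt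
Reagents that add atoms: pivaloyl chloride, CC(C)(C)C(Cl)=O
Why: Simple O-acylation of the phenol, which installs the acyloxy group that later lowers the migratory aptitude of ring D.

Step 4
Reactants: 7 2-methoxy-4-(4,4,5,5-tetramethyl-1,3,2-dioxaborolan-2-yl)phenyl pivalate
Product: 8 [3-methoxy-4-(pivaloyloxy)phenyl]boronic acid
Conditions: NaIO4, NH4OAc, acetone/H2O, rt
Reagents that add atoms: water, O
Why: Periodate glycol cleavage destroys the pinacol released in the hydrolysis equilibrium, so the free boronic acid needed for transmetalation to palladium should form while the pivalate stays intact.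

Step 5
Reactants: 5 6-bromo-8-methoxy-4H-chromen-4-one; 8 [3-methoxy-4-(pivaloyloxy)phenyl]boronic acid
Product: 9 (2S)-6-bromo-8-methoxy-2-[3-methoxy-4-(pivaloyloxy)phenyl]chroman-4-one
Conditions: Pd(OCOCF3)2 (5 mol%), (R)-t-BuPyOx (6 mol%), NH4PF6 (30 mol%), H2O (5 equiv), ClCH2CH2Cl, 60 °C
Reagents that add atoms: none
Why: Asymmetric conjugate addition of an arylboronic acid to a chromone under divalent palladium should set C2 through the chiral pyridine-oxazoline ligand in the aryl insertion, and since the metal stays divalent the aryl bromide is not touched.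

Step 6
Reactants: 9 (2S)-6-bromo-8-methoxy-2-[3-methoxy-4-(pivaloyloxy)phenyl]chroman-4-one
Product: 11 methyl (2S,3S)-5-bromo-7-methoxy-2-[3-methoxy-4-(pivaloyloxy)phenyl]-2,3-dihydro-1-benzofuran-3-carboxylate (2,3-trans), via enol ether 10 (not isolated)
Conditions: HC(OMe)3, conc. H2SO4 (cat.), rt; then PhI(OAc)2, rt; aq. NaHCO3 work-up
Reagents that add atoms: trimethyl orthoformate, COC(OC)OC
Why: Acid and orthoformate turn ketone 9 into enol ether 10, electrophilic trivalent iodine adds to C3 trans to the pseudo-equatorial C2 aryl group while methanol closes the C4 ketal, and the ring C carbon C4a, antiperiplanar to the equatorial C3–I bond, shifts from C4 to C3 as iodobenzene leaves; the dimethoxycarbenium ion left at C4 loses a methyl group to acetate and becomes the ester. The closest known reaction type is the trivalent-iodine or thallium trinitrate oxidative 1,2-aryl shift of aryl ketones, which is established for the contraction of flavanones to 2-aryl-2,3-dihydrobenzofuran-3-carboxylates. The dihydrofuran ring is not closed by a new bond to oxygen but arises by contraction of the pyranone through a bridged, phenonium-like 1,2-shift, the O1–C2 bond staying intact. The new stereocenter C3 is controlled by C2: iodine enters anti to the aryl group and the shift inverts C3, which places the ester trans to the aryl group, the arrangement that is also thermodynamically preferred. The step needs C4a and not the C2 aryl group to migrate and C2 to stay closed; the migrating carbon is activated by the ortho ring oxygen, the C2 aryl group is deactivated by its pivaloyloxy group and sits equatorial where it cannot align with the C3–I bond, and the acidic medium gives no phenoxide elimination.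

Step 7
Reactants: 11 methyl (2S,3S)-5-bromo-7-methoxy-2-[3-methoxy-4-(pivaloyloxy)phenyl]-2,3-dihydro-1-benzofuran-3-carboxylate
Product: 12 4-[(2S,3R)-5-bromo-3-(hydroxymethyl)-7-methoxy-2,3-dihydro-1-benzofuran-2-yl]-2-methoxyphenol
Conditions: LiAlH4, THF, 0 °C
Reagents that add atoms: none
Why: Hydride reduction should convert the methyl ester into the hydroxymethyl group and cleave the pivalate in the same operation, while the aryl bromide is inert at 0 °C and C3 is no longer epimerisable afterwards.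

Step 8
Reactants: 12 4-[(2S,3R)-5-bromo-3-(hydroxymethyl)-7-methoxy-2,3-dihydro-1-benzofuran-2-yl]-2-methoxyphenol
Product: 13 (2S,3R)-5-bromo-7-methoxy-2-(3-methoxy-4-TIPSO-phenyl)-3-(TIPSO-methyl)-2,3-dihydro-1-benzofuran
Conditions: TIPSCl, imidazole, DMF, rt
Reagents that add atoms: chlorotriisopropylsilane, CC(C)[Si](Cl)(C(C)C)C(C)C
Why: Silylation of the phenol and the primary alcohol gives base-stable ethers that survive organolithium, enolate and borohydride steps and fall to fluoride at the end.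

Step 9
Reactants: 13 (2S,3R)-5-bromo-7-methoxy-2-(3-methoxy-4-TIPSO-phenyl)-3-(TIPSO-methyl)-2,3-dihydro-1-benzofuran
Product: 16 [(2S,3R)-7-methoxy-2-(3-methoxy-4-TIPSO-phenyl)-3-(TIPSO-methyl)-2,3-dihydro-1-benzofuran-5-yl]methanol, via aryllithium 14 (not isolated), via aldehyde 15 (not isolated)
Conditions: n-BuLi, THF, −78 °C; DMF, −78 to 0 °C; then MeOH, NaBH4, 0 °C
Reagents that add atoms: N,N-dimethylformamide, CN(C)C=O
Why: Bromine–lithium exchange, formylation of the aryllithium with DMF and borohydride reduction of the aldehyde in the same flask should give the benzylic alcohol without touching either stereocenter.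

Step 10
Reactants: 16 [(2S,3R)-7-methoxy-2-(3-methoxy-4-TIPSO-phenyl)-3-(TIPSO-methyl)-2,3-dihydro-1-benzofuran-5-yl]methanol
Product: 17 (2S,3R)-5-(bromomethyl)-7-methoxy-2-(3-methoxy-4-TIPSO-phenyl)-3-(TIPSO-methyl)-2,3-dihydro-1-benzofuran
Conditions: CBr4, PPh3, CH2Cl2, 0 °C
Reagents that add atoms: tetrabromomethane, BrC(Br)(Br)Br
Why: The Appel reaction converts the benzylic alcohol into the bromide under neutral conditions that spare the silyl ethers; the bromide is used at once.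

Step 11
Reactants: 18 (4R)-4-benzyl-1,3-oxazolidin-2-one; 19 methyl 4-chloro-4-oxobutanoate
Product: 21 methyl 4-[(4R)-4-benzyl-2-oxo-1,3-oxazolidin-3-yl]-4-oxobutanoate, via lithium amide 20 (not isolated)
Conditions: n-BuLi, THF, −78 °C; then 19, −78 to 0 °C
Reagents that add atoms: none
Why: N-acylation of the lithiated oxazolidinone with the acid chloride is the standard entry to the auxiliary-bearing succinate.

Step 12
Reactants: 21 methyl 4-[(4R)-4-benzyl-2-oxo-1,3-oxazolidin-3-yl]-4-oxobutanoate; 17 (2S,3R)-5-(bromomethyl)-7-methoxy-2-(3-methoxy-4-TIPSO-phenyl)-3-(TIPSO-methyl)-2,3-dihydro-1-benzofuran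
Product: 23 methyl (3R)-4-[(4R)-4-benzyl-2-oxo-1,3-oxazolidin-3-yl]-3-{[(2S,3R)-7-methoxy-2-(3-methoxy-4-TIPSO-phenyl)-3-(TIPSO-methyl)-2,3-dihydro-1-benzofuran-5-yl]methyl}-4-oxobutanoate, via sodium enolate 22 (not isolated)
Conditions: NaN(SiMe3)2, THF, −78 °C; then 17, −78 to −40 °C
Reagents that add atoms: none
Why: Evans alkylation: the imide is deprotonated selectively next to the imide carbonyl, and the chelated (Z)-enolate takes the benzylic bromide on the face away from the auxiliary benzyl group, which sets the (3R) center.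

Step 13
Reactants: 23 methyl (3R)-4-[(4R)-4-benzyl-2-oxo-1,3-oxazolidin-3-yl]-3-{[(2S,3R)-7-methoxy-2-(3-methoxy-4-TIPSO-phenyl)-3-(TIPSO-methyl)-2,3-dihydro-1-benzofuran-5-yl]methyl}-4-oxobutanoate
Product: 25 (4R)-4-{[(2S,3R)-7-methoxy-2-(3-methoxy-4-TIPSO-phenyl)-3-(TIPSO-methyl)-2,3-dihydro-1-benzofuran-5-yl]methyl}oxolan-2-one, via hydroxy ester 24 (not isolated)
Conditions: NaBH4, THF/H2O (4:1), 0 °C to rt; then aq. citric acid (pH 4), rt
Reagents that add atoms: none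
Why: Borohydride reduces the activated imide carbonyl to the primary alcohol and leaves the methyl ester, and the γ-hydroxy ester then lactonises by 5-exo-trig acyl substitution with the stereocenter untouched.

Step 14
Reactants: 26 methyl 3-bromo-4-hydroxy-5-methoxybenzoate
Product: 27 methyl 3-bromo-4-TBSO-5-methoxybenzoate
Conditions: TBSCl, imidazole, DMF, rt
Reagents that add atoms: tert-butyldimethylsilyl chloride, CC(C)(C)[Si](C)(C)Cl
Why: Silylation of the phenol masks it for the organozinc, aldol and enolate chemistry that follows.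

Step 15
Reactants: 27 methyl 3-bromo-4-TBSO-5-methoxybenzoate; 28 (2-tert-butoxy-2-oxoethyl)zinc bromide
Product: 29 methyl 3-(2-tert-butoxy-2-oxoethyl)-4-TBSO-5-methoxybenzoate
Conditions: Pd2(dba)3 (2 mol%), XPhos (8 mol%), THF, 60 °C
Reagents that add atoms: none
Why: Negishi coupling of the Reformatsky reagent with the aryl bromide under zerovalent palladium gives the arylacetate, and the zinc enolate is mild enough to leave the methyl benzoate alone.

Step 16
Reactants: 29 methyl 3-(2-tert-butoxy-2-oxoethyl)-4-TBSO-5-methoxybenzoate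
Product: 30 [2-TBSO-3-methoxy-5-(methoxycarbonyl)phenyl]acetic acid
Conditions: TFA, CH2Cl2, 0 °C to rt
Reagents that add atoms: none
Why: Acidolysis cleaves only the tert-butyl ester with loss of isobutene, while the methyl ester and the hindered aryl silyl ether should persist.

Step 17
Reactants: 30 [2-TBSO-3-methoxy-5-(methoxycarbonyl)phenyl]acetic acid; 31 (4S)-4-benzyl-1,3-oxazolidin-2-one
Product: 33 methyl 3-{2-[(4S)-4-benzyl-2-oxo-1,3-oxazolidin-3-yl]-2-oxoethyl}-4-TBSO-5-methoxybenzoate, via mixed anhydride 32 (not isolated)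
Conditions: PivCl, Et3N, THF, −20 °C; then 31, LiCl, rt
Reagents that add atoms: none
Why: The mixed pivalic anhydride acylates the oxazolidinone under LiCl/Et3N activation at the less hindered arylacetyl carbonyl.

Step 18
Reactants: 34 4-hydroxy-3-methoxybenzaldehyde (vanillin)
Product: 35 4-TBSO-3-methoxybenzaldehyde
Conditions: TBSCl, imidazole, DMF, rt
Reagents that add atoms: tert-butyldimethylsilyl chloride, CC(C)(C)[Si](C)(C)Cl
Why: Silylation of the phenol gives the non-enolisable aldehyde partner for the aldol.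

Step 19
Reactants: 33 methyl 3-{2-[(4S)-4-benzyl-2-oxo-1,3-oxazolidin-3-yl]-2-oxoethyl}-4-TBSO-5-methoxybenzoate; 35 4-TBSO-3-methoxybenzaldehyde
Product: 37 methyl 3-{(2R,3S)-1-[(4S)-4-benzyl-2-oxo-1,3-oxazolidin-3-yl]-3-hydroxy-3-(3-methoxy-4-TBSO-phenyl)-1-oxopropan-2-yl}-4-TBSO-5-methoxybenzoate, via silyl ether 36 (not isolated)
Conditions: MgCl2 (20 mol%), Et3N, Me3SiCl, EtOAc, rt; then AcOH/THF/H2O, rt
Reagents that add atoms: none
Why: Magnesium-halide-catalysed Evans anti-aldol: soft enolisation gives the chelated (Z)-enolate, the aromatic aldehyde adds through a boat transition state on the face away from the auxiliary benzyl group, and silyl trapping of the aldolate prevents retro-aldol, which sets the (2R,3S) anti pair.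

Step 20
Reactants: 37 methyl 3-{(2R,3S)-1-[(4S)-4-benzyl-2-oxo-1,3-oxazolidin-3-yl]-3-hydroxy-3-(3-methoxy-4-TBSO-phenyl)-1-oxopropan-2-yl}-4-TBSO-5-methoxybenzoate
Product: 38 methyl 3-[(1S,2S)-1,3-dihydroxy-1-(3-methoxy-4-TBSO-phenyl)propan-2-yl]-4-TBSO-5-methoxybenzoate
Conditions: LiBH4, MeOH (1 equiv), THF, 0 °C
Reagents that add atoms: none
Why: Reductive removal of the auxiliary with LiBH4 is fast at the activated imide carbonyl and should leave the aromatic methyl ester, so the labile α-aryl center is fixed as a 1,3-diol.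

Step 21
Reactants: 38 methyl 3-[(1S,2S)-1,3-dihydroxy-1-(3-methoxy-4-TBSO-phenyl)propan-2-yl]-4-TBSO-5-methoxybenzoate
Product: 39 methyl 3-[(1S,2S)-1,3-bis(TBSO)-1-(3-methoxy-4-TBSO-phenyl)propan-2-yl]-4-TBSO-5-methoxybenzoate
Conditions: TBSOTf, 2,6-lutidine, CH2Cl2, −78 to 0 °C
Reagents that add atoms: tert-butyldimethylsilyl triflate, CC(C)(C)[Si](C)(C)OS(=O)(=O)C(F)(F)F
Why: The silyl triflate silylates the primary and the hindered benzylic secondary alcohol under buffered conditions without ionising the benzylic position.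

Step 22
Reactants: 39 methyl 3-[(1S,2S)-1,3-bis(TBSO)-1-(3-methoxy-4-TBSO-phenyl)propan-2-yl]-4-TBSO-5-methoxybenzoate
Product: 40 {3-[(1S,2S)-1,3-bis(TBSO)-1-(3-methoxy-4-TBSO-phenyl)propan-2-yl]-4-TBSO-5-methoxyphenyl}methanol
Conditions: i-Bu2AlH, CH2Cl2, −78 to 0 °C
Reagents that add atoms: none
Why: Hydride reduction of the benzoate ester gives the benzylic alcohol and is compatible with the four silyl ethers.

Step 23
Reactants: 40 {3-[(1S,2S)-1,3-bis(TBSO)-1-(3-methoxy-4-TBSO-phenyl)propan-2-yl]-4-TBSO-5-methoxyphenyl}methanol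
Product: 41 1-(bromomethyl)-3-[(1S,2S)-1,3-bis(TBSO)-1-(3-methoxy-4-TBSO-phenyl)propan-2-yl]-4-TBSO-5-methoxybenzene
Conditions: CBr4, PPh3, CH2Cl2, 0 °C
Reagents that add atoms: tetrabromomethane, BrC(Br)(Br)Br
Why: The Appel reaction acts only on the free primary benzylic alcohol and gives the electrophile for the lactone alkylation.

Step 24
Reactants: 25 (4R)-4-{[(2S,3R)-7-methoxy-2-(3-methoxy-4-TIPSO-phenyl)-3-(TIPSO-methyl)-2,3-dihydro-1-benzofuran-5-yl]methyl}oxolan-2-one; 41 1-(bromomethyl)-3-[(1S,2S)-1,3-bis(TBSO)-1-(3-methoxy-4-TBSO-phenyl)propan-2-yl]-4-TBSO-5-methoxybenzene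
Product: 43 (3R,4R)-3-{[3-[(1S,2S)-1,3-bis(TBSO)-1-(3-methoxy-4-TBSO-phenyl)propan-2-yl]-4-TBSO-5-methoxyphenyl]methyl}-4-{[(2S,3R)-7-methoxy-2-(3-methoxy-4-TIPSO-phenyl)-3-(TIPSO-methyl)-2,3-dihydro-1-benzofuran-5-yl]methyl}oxolan-2-one, via lithium enolate 42 (not isolated)
Conditions: LiN(SiMe3)2, THF, −78 °C; then 41, −78 to −30 °C
Reagents that add atoms: none
Why: Alkylation of the butyrolactone enolate occurs anti to the C4 arylmethyl group, so the new C3 center should be set trans (3R) by substrate control, as in the standard construction of dibenzylbutyrolactone lignans.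

Step 25
Reactants: 43 (3R,4R)-3-{[3-[(1S,2S)-1,3-bis(TBSO)-1-(3-methoxy-4-TBSO-phenyl)propan-2-yl]-4-TBSO-5-methoxyphenyl]methyl}-4-{[(2S,3R)-7-methoxy-2-(3-methoxy-4-TIPSO-phenyl)-3-(TIPSO-methyl)-2,3-dihydro-1-benzofuran-5-yl]methyl}oxolan-2-one
Product: 44 (3R,4R)-3-{[3-[(1S,2S)-1,3-dihydroxy-1-(4-hydroxy-3-methoxyphenyl)propan-2-yl]-4-hydroxy-5-methoxyphenyl]methyl}-4-{[(2S,3R)-2-(4-hydroxy-3-methoxyphenyl)-3-(hydroxymethyl)-7-methoxy-2,3-dihydro-1-benzofuran-5-yl]methyl}oxolan-2-one (CNP0186558.2)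
Conditions: Bu4NF, AcOH, THF, 0 °C to rt
Reagents that add atoms: none
Why: Acetic-acid-buffered fluoride desilylation removes all six silyl ethers without acid, so the benzylic alcohol next to the free ring B phenol should neither epimerise nor cyclise, and the trans lactone is the stable epimer.

**Compound list**

1 | 1-(2-hydroxy-3-methoxyphenyl)ethan-1-one | CC(=O)c1cccc(OC)c1O | starting material
2 | 1-(5-bromo-2-hydroxy-3-methoxyphenyl)ethan-1-one | CC(=O)c1cc(Br)cc(OC)c1O | intermediate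
3 | N,N-dimethylformamide dimethyl acetal | COC(OC)N(C)C | starting material
4 | (E)-1-(5-bromo-2-hydroxy-3-methoxyphenyl)-3-(dimethylamino)prop-2-en-1-one | CN(C)/C=C/C(=O)c1cc(Br)cc(OC)c1O | intermediate
5 | 6-bromo-8-methoxy-4H-chromen-4-one | O=c1ccoc2c(OC)cc(Br)cc12 | intermediate
6 | 2-methoxy-4-(4,4,5,5-tetramethyl-1,3,2-dioxaborolan-2-yl)phenol | COc1cc(B2OC(C)(C)C(C)(C)O2)ccc1O | starting material
7 | 2-methoxy-4-(4,4,5,5-tetramethyl-1,3,2-dioxaborolan-2-yl)phenyl pivalate | COc1cc(B2OC(C)(C)C(C)(C)O2)ccc1OC(=O)C(C)(C)C | intermediate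
8 | [3-methoxy-4-(pivaloyloxy)phenyl]boronic acid | COc1cc(B(O)O)ccc1OC(=O)C(C)(C)C | intermediate
9 | (2S)-6-bromo-8-methoxy-2-[3-methoxy-4-(pivaloyloxy)phenyl]chroman-4-one | Brc1cc(OC)c2c(c1)C(=O)C[C@@H](c1ccc(OC(=O)C(C)(C)C)c(OC)c1)O2 | intermediate
10 | (2S)-6-bromo-4,8-dimethoxy-2-[3-methoxy-4-(pivaloyloxy)phenyl]-2H-chromene | Brc1cc(OC)c2c(c1)C(OC)=C[C@@H](c1ccc(OC(=O)C(C)(C)C)c(OC)c1)O2 | intermediate
11 | methyl (2S,3S)-5-bromo-7-methoxy-2-[3-methoxy-4-(pivaloyloxy)phenyl]-2,3-dihydro-1-benzofuran-3-carboxylate (trans) | Brc1cc(OC)c2c(c1)[C@H](C(=O)OC)[C@@H](c1ccc(OC(=O)C(C)(C)C)c(OC)c1)O2 | intermediate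
12 | 4-[(2S,3R)-5-bromo-3-(hydroxymethyl)-7-methoxy-2,3-dihydro-1-benzofuran-2-yl]-2-methoxyphenol | Brc1cc(OC)c2c(c1)[C@H](CO)[C@@H](c1ccc(O)c(OC)c1)O2 | intermediate
13 | (2S,3R)-5-bromo-7-methoxy-2-(3-methoxy-4-TIPSO-phenyl)-3-(TIPSO-methyl)-2,3-dihydro-1-benzofuran | Brc1cc(OC)c2c(c1)[C@H](CO[Si](C(C)C)(C(C)C)C(C)C)[C@@H](c1ccc(O[Si](C(C)C)(C(C)C)C(C)C)c(OC)c1)O2 | intermediate
14 | aryllithium from 13 (Li at C5) | [Li]c1cc(OC)c2c(c1)[C@H](CO[Si](C(C)C)(C(C)C)C(C)C)[C@@H](c1ccc(O[Si](C(C)C)(C(C)C)C(C)C)c(OC)c1)O2 | intermediate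
15 | (2S,3R)-7-methoxy-2-(3-methoxy-4-TIPSO-phenyl)-3-(TIPSO-methyl)-2,3-dihydro-1-benzofuran-5-carbaldehyde | O=Cc1cc(OC)c2c(c1)[C@H](CO[Si](C(C)C)(C(C)C)C(C)C)[C@@H](c1ccc(O[Si](C(C)C)(C(C)C)C(C)C)c(OC)c1)O2 | intermediate
16 | [(2S,3R)-7-methoxy-2-(3-methoxy-4-TIPSO-phenyl)-3-(TIPSO-methyl)-2,3-dihydro-1-benzofuran-5-yl]methanol | OCc1cc(OC)c2c(c1)[C@H](CO[Si](C(C)C)(C(C)C)C(C)C)[C@@H](c1ccc(O[Si](C(C)C)(C(C)C)C(C)C)c(OC)c1)O2 | intermediate
17 | (2S,3R)-5-(bromomethyl)-7-methoxy-2-(3-methoxy-4-TIPSO-phenyl)-3-(TIPSO-methyl)-2,3-dihydro-1-benzofuran | BrCc1cc(OC)c2c(c1)[C@H](CO[Si](C(C)C)(C(C)C)C(C)C)[C@@H](c1ccc(O[Si](C(C)C)(C(C)C)C(C)C)c(OC)c1)O2 | intermediate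
18 | (4R)-4-benzyl-1,3-oxazolidin-2-one | O=C1N[C@H](Cc2ccccc2)CO1 | starting material
19 | methyl 4-chloro-4-oxobutanoate | COC(=O)CCC(Cl)=O | starting material
20 | lithium amide of 18 | [Li]N1[C@H](Cc2ccccc2)COC1=O | intermediate
21 | methyl 4-[(4R)-4-benzyl-2-oxo-1,3-oxazolidin-3-yl]-4-oxobutanoate | COC(=O)CCC(=O)N1[C@H](Cc2ccccc2)COC1=O | intermediate
22 | sodium (Z)-enolate of 21 | COC(=O)C/C=C(\O[Na])N1[C@H](Cc2ccccc2)COC1=O | intermediate
23 | methyl (3R)-4-[(4R)-4-benzyl-2-oxo-1,3-oxazolidin-3-yl]-3-{[(2S,3R)-7-methoxy-2-(3-methoxy-4-TIPSO-phenyl)-3-(TIPSO-methyl)-2,3-dihydro-1-benzofuran-5-yl]methyl}-4-oxobutanoate | COC(=O)C[C@@H](Cc1cc(OC)c2c(c1)[C@H](CO[Si](C(C)C)(C(C)C)C(C)C)[C@@H](c1ccc(O[Si](C(C)C)(C(C)C)C(C)C)c(OC)c1)O2)C(=O)N1[C@H](Cc2ccccc2)COC1=O | intermediate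
24 | methyl (3R)-4-hydroxy-3-{[(2S,3R)-7-methoxy-2-(3-methoxy-4-TIPSO-phenyl)-3-(TIPSO-methyl)-2,3-dihydro-1-benzofuran-5-yl]methyl}butanoate | COC(=O)C[C@@H](Cc1cc(OC)c2c(c1)[C@H](CO[Si](C(C)C)(C(C)C)C(C)C)[C@@H](c1ccc(O[Si](C(C)C)(C(C)C)C(C)C)c(OC)c1)O2)CO | intermediate
25 | (4R)-4-{[(2S,3R)-7-methoxy-2-(3-methoxy-4-TIPSO-phenyl)-3-(TIPSO-methyl)-2,3-dihydro-1-benzofuran-5-yl]methyl}oxolan-2-one | O=C1C[C@@H](Cc2cc(OC)c3c(c2)[C@H](CO[Si](C(C)C)(C(C)C)C(C)C)[C@@H](c2ccc(O[Si](C(C)C)(C(C)C)C(C)C)c(OC)c2)O3)CO1 | intermediate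
26 | methyl 3-bromo-4-hydroxy-5-methoxybenzoate | COC(=O)c1cc(Br)c(O)c(OC)c1 | starting material
27 | methyl 3-bromo-4-TBSO-5-methoxybenzoate | COC(=O)c1cc(Br)c(O[Si](C)(C)C(C)(C)C)c(OC)c1 | intermediate
28 | (2-tert-butoxy-2-oxoethyl)zinc bromide | CC(C)(C)OC(=O)C[Zn]Br | starting material
29 | methyl 3-(2-tert-butoxy-2-oxoethyl)-4-TBSO-5-methoxybenzoate | COC(=O)c1cc(CC(=O)OC(C)(C)C)c(O[Si](C)(C)C(C)(C)C)c(OC)c1 | intermediate
30 | [2-TBSO-3-methoxy-5-(methoxycarbonyl)phenyl]acetic acid | COC(=O)c1cc(CC(=O)O)c(O[Si](C)(C)C(C)(C)C)c(OC)c1 | intermediate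
31 | (4S)-4-benzyl-1,3-oxazolidin-2-one | O=C1N[C@@H](Cc2ccccc2)CO1 | starting material
32 | mixed pivalic anhydride of 30 | COC(=O)c1cc(CC(=O)OC(=O)C(C)(C)C)c(O[Si](C)(C)C(C)(C)C)c(OC)c1 | intermediate
33 | methyl 3-{2-[(4S)-4-benzyl-2-oxo-1,3-oxazolidin-3-yl]-2-oxoethyl}-4-TBSO-5-methoxybenzoate | COC(=O)c1cc(CC(=O)N2[C@@H](Cc3ccccc3)COC2=O)c(O[Si](C)(C)C(C)(C)C)c(OC)c1 | intermediate
34 | 4-hydroxy-3-methoxybenzaldehyde (vanillin) | COc1cc(C=O)ccc1O | starting material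
35 | 4-TBSO-3-methoxybenzaldehyde | COc1cc(C=O)ccc1O[Si](C)(C)C(C)(C)C | intermediate
36 | trimethylsilyl ether of 37 (at the C3 hydroxyl of the propanoyl chain) | COc1cc([C@@H](O[Si](C)(C)C)[C@H](C(=O)N2[C@@H](Cc3ccccc3)COC2=O)c2cc(C(=O)OC)cc(OC)c2O[Si](C)(C)C(C)(C)C)ccc1O[Si](C)(C)C(C)(C)C | intermediate
37 | methyl 3-{(2R,3S)-1-[(4S)-4-benzyl-2-oxo-1,3-oxazolidin-3-yl]-3-hydroxy-3-(3-methoxy-4-TBSO-phenyl)-1-oxopropan-2-yl}-4-TBSO-5-methoxybenzoate | COc1cc([C@@H](O)[C@H](C(=O)N2[C@@H](Cc3ccccc3)COC2=O)c2cc(C(=O)OC)cc(OC)c2O[Si](C)(C)C(C)(C)C)ccc1O[Si](C)(C)C(C)(C)C | intermediate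
38 | methyl 3-[(1S,2S)-1,3-dihydroxy-1-(3-methoxy-4-TBSO-phenyl)propan-2-yl]-4-TBSO-5-methoxybenzoate | COc1cc([C@@H](O)[C@H](CO)c2cc(C(=O)OC)cc(OC)c2O[Si](C)(C)C(C)(C)C)ccc1O[Si](C)(C)C(C)(C)C | intermediate
39 | methyl 3-[(1S,2S)-1,3-bis(TBSO)-1-(3-methoxy-4-TBSO-phenyl)propan-2-yl]-4-TBSO-5-methoxybenzoate | COc1cc([C@@H](O[Si](C)(C)C(C)(C)C)[C@H](CO[Si](C)(C)C(C)(C)C)c2cc(C(=O)OC)cc(OC)c2O[Si](C)(C)C(C)(C)C)ccc1O[Si](C)(C)C(C)(C)C | intermediate
40 | {3-[(1S,2S)-1,3-bis(TBSO)-1-(3-methoxy-4-TBSO-phenyl)propan-2-yl]-4-TBSO-5-methoxyphenyl}methanol | COc1cc([C@@H](O[Si](C)(C)C(C)(C)C)[C@H](CO[Si](C)(C)C(C)(C)C)c2cc(CO)cc(OC)c2O[Si](C)(C)C(C)(C)C)ccc1O[Si](C)(C)C(C)(C)C | intermediate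
41 | 1-(bromomethyl)-3-[(1S,2S)-1,3-bis(TBSO)-1-(3-methoxy-4-TBSO-phenyl)propan-2-yl]-4-TBSO-5-methoxybenzene | COc1cc([C@@H](O[Si](C)(C)C(C)(C)C)[C@H](CO[Si](C)(C)C(C)(C)C)c2cc(CBr)cc(OC)c2O[Si](C)(C)C(C)(C)C)ccc1O[Si](C)(C)C(C)(C)C | intermediate
42 | lithium enolate of 25 | [Li]OC1=C[C@@H](Cc2cc(OC)c3c(c2)[C@H](CO[Si](C(C)C)(C(C)C)C(C)C)[C@@H](c2ccc(O[Si](C(C)C)(C(C)C)C(C)C)c(OC)c2)O3)CO1 | intermediate
43 | hexasilyl ether of the target: (3R,4R)-3-{[3-[(1S,2S)-1,3-bis(TBSO)-1-(3-methoxy-4-TBSO-phenyl)propan-2-yl]-4-TBSO-5-methoxyphenyl]methyl}-4-{[(2S,3R)-7-methoxy-2-(3-methoxy-4-TIPSO-phenyl)-3-(TIPSO-methyl)-2,3-dihydro-1-benzofuran-5-yl]methyl}oxolan-2-one | COc1cc([C@@H](O[Si](C)(C)C(C)(C)C)[C@H](CO[Si](C)(C)C(C)(C)C)c2cc(C[C@H]3C(=O)OC[C@@H]3Cc3cc(OC)c4c(c3)[C@H](CO[Si](C(C)C)(C(C)C)C(C)C)[C@@H](c3ccc(O[Si](C(C)C)(C(C)C)C(C)C)c(OC)c3)O4)cc(OC)c2O[Si](C)(C)C(C)(C)C)ccc1O[Si](C)(C)C(C)(C)C | intermediate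
44 | CNP0186558.2: (3R,4R)-3-{[3-[(1S,2S)-1,3-dihydroxy-1-(4-hydroxy-3-methoxyphenyl)propan-2-yl]-4-hydroxy-5-methoxyphenyl]methyl}-4-{[(2S,3R)-2-(4-hydroxy-3-methoxyphenyl)-3-(hydroxymethyl)-7-methoxy-2,3-dihydro-1-benzofuran-5-yl]methyl}oxolan-2-one | COc1cc([C@@H](O)[C@H](CO)c2cc(C[C@H]3C(=O)OC[C@@H]3Cc3cc(OC)c4c(c3)[C@H](CO)[C@@H](c3ccc(O)c(OC)c3)O4)cc(OC)c2O)ccc1O | target

**Step count and risks**

Total step count: 25. Longest linear sequence: 12 steps (steps 1, 2, 5, 6, 7, 8, 9, 10, 12, 13, 24, 25).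

The three steps most likely to fail:

1. Step 6 (ring contraction). The C2 aryl group may migrate instead of the ring C carbon, or the enol ether may only be dehydrogenated or methoxylated at C3, so that little ester 11 forms. The fallback runs from 9 back to 11 and makes the same C3–C3a bond by a Wolff ring contraction through a carbene instead of an iodonium species. Ketone 9 is C-acylated at C3 (LiN(SiMe3)2, CF3CO2CH2CF3, THF, −78 °C) to the 3-trifluoroacetyl ketone F1, and deacylative diazo transfer (MsN3, Et3N, H2O, MeCN) gives the 3-diazochroman-4-one F2. Irradiation at 365 nm in MeOH expels nitrogen, the ring C carbon shifts from C4 to the carbene carbon C3, and the ring-contracted ketene F3 is trapped by methanol as the ester, expected largely as the cis epimer F4 after protonation anti to the C2 aryl group. DBU in CH2Cl2 then equilibrates C3 to the trans ester 11.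

2. Step 19 (anti-aldol). The hindered ortho-silyloxy arylacetyl imide may react slowly, with poor anti selectivity or with the opposite facial sense, which would give the wrong C7/C8 pair. The fallback runs from 30 and 18 back to 39 and sets C7 by Felkin–Anh addition of an aryl Grignard reagent instead of an aldol. Acid 30 is coupled with auxiliary 18 through mixed anhydride 32 to the (4R)-imide F5. Its titanium enolate (TiCl4, i-Pr2NEt, CH2Cl2, 0 °C) is hydroxymethylated with 1,3,5-trioxane/TiCl4 anti to the auxiliary benzyl group to give the (2S)-3-hydroxypropanoyl imide F6. TBSCl/imidazole gives the silyl ether F7, LiBH4 removes the auxiliary to give the primary alcohol F8, and Dess–Martin periodinane (NaHCO3, CH2Cl2, 0 °C) gives the α-aryl aldehyde F9, which is used at once. The Grignard reagent F11, made from (4-bromo-2-methoxyphenoxy)(tert-butyl)dimethylsilane F10 and Mg in THF, is added at −78 °C. With the ring B aryl group as the large substituent, Felkin–Anh attack should give the (1S,2S) alcohol F12, which TBSOTf/2,6-lutidine converts into 39.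

3. Step 5 (asymmetric conjugate addition). Conversion may be low with the 8-methoxychromone, boronic acid 8 may protodeboronate, or the enantioselection may be insufficient or opposite. The fallback runs from 2 and 34 back to 9 and builds the flavanone racemic by oxa-Michael closure, then resolves it. Claisen–Schmidt condensation of 2 with vanillin 34 (KOH, EtOH) gives the 2'-hydroxychalcone F13, NaOAc in refluxing EtOH closes it to the racemic flavanone F14, and PivCl/Et3N gives the racemic pivalate F15. Preparative chromatography on a cellulose tris(3,5-dimethylphenylcarbamate) phase delivers 9, and the (2R)-enantiomer F16 is set aside.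

**Further compounds**

F1 | step 6 | (2S)-6-bromo-8-methoxy-2-[3-methoxy-4-(pivaloyloxy)phenyl]-3-(trifluoroacetyl)chroman-4-one | Brc1cc(OC)c2c(c1)C(=O)C(C(=O)C(F)(F)F)[C@@H](c1ccc(OC(=O)C(C)(C)C)c(OC)c1)O2
F2 | step 6 | (2R)-6-bromo-3-diazo-8-methoxy-2-[3-methoxy-4-(pivaloyloxy)phenyl]chroman-4-one | Brc1cc(OC)c2c(c1)C(=O)C(=[N+]=[N-])[C@@H](c1ccc(OC(=O)C(C)(C)C)c(OC)c1)O2
F3 | step 6 | {5-bromo-7-methoxy-2-[3-methoxy-4-(pivaloyloxy)phenyl]-1-benzofuran-3(2H)-ylidene}methanone (ketene, C2 as in 9) | Brc1cc(OC)c2c(c1)C(=C=O)[C@@H](c1ccc(OC(=O)C(C)(C)C)c(OC)c1)O2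
F4 | step 6 | methyl (2S,3R)-5-bromo-7-methoxy-2-[3-methoxy-4-(pivaloyloxy)phenyl]-2,3-dihydro-1-benzofuran-3-carboxylate (cis) | Brc1cc(OC)c2c(c1)[C@@H](C(=O)OC)[C@@H](c1ccc(OC(=O)C(C)(C)C)c(OC)c1)O2
F5 | step 19 | methyl 3-{2-[(4R)-4-benzyl-2-oxo-1,3-oxazolidin-3-yl]-2-oxoethyl}-4-TBSO-5-methoxybenzoate | COC(=O)c1cc(CC(=O)N2[C@H](Cc3ccccc3)COC2=O)c(O[Si](C)(C)C(C)(C)C)c(OC)c1
F6 | step 19 | methyl 3-{(2S)-1-[(4R)-4-benzyl-2-oxo-1,3-oxazolidin-3-yl]-3-hydroxy-1-oxopropan-2-yl}-4-TBSO-5-methoxybenzoate | O=C(N1[C@H](Cc2ccccc2)COC1=O)[C@H](CO)c1cc(C(=O)OC)cc(OC)c1O[Si](C)(C)C(C)(C)C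
F7 | step 19 | methyl 3-{(2S)-1-[(4R)-4-benzyl-2-oxo-1,3-oxazolidin-3-yl]-1-oxo-3-TBSO-propan-2-yl}-4-TBSO-5-methoxybenzoate | O=C(N1[C@H](Cc2ccccc2)COC1=O)[C@H](CO[Si](C)(C)C(C)(C)C)c1cc(C(=O)OC)cc(OC)c1O[Si](C)(C)C(C)(C)C
F8 | step 19 | methyl 3-[(2R)-1-hydroxy-3-TBSO-propan-2-yl]-4-TBSO-5-methoxybenzoate | OC[C@H](CO[Si](C)(C)C(C)(C)C)c1cc(C(=O)OC)cc(OC)c1O[Si](C)(C)C(C)(C)C
F9 | step 19 | methyl 3-[(2S)-1-oxo-3-TBSO-propan-2-yl]-4-TBSO-5-methoxybenzoate | O=C[C@H](CO[Si](C)(C)C(C)(C)C)c1cc(C(=O)OC)cc(OC)c1O[Si](C)(C)C(C)(C)C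
F10 | step 19 | (4-bromo-2-methoxyphenoxy)(tert-butyl)dimethylsilane | COc1cc(Br)ccc1O[Si](C)(C)C(C)(C)C
F11 | step 19 | (3-methoxy-4-TBSO-phenyl)magnesium bromide | COc1cc([Mg]Br)ccc1O[Si](C)(C)C(C)(C)C
F12 | step 19 | methyl 3-[(1S,2S)-1-hydroxy-1-(3-methoxy-4-TBSO-phenyl)-3-TBSO-propan-2-yl]-4-TBSO-5-methoxybenzoate | COc1cc([C@@H](O)[C@H](CO[Si](C)(C)C(C)(C)C)c2cc(C(=O)OC)cc(OC)c2O[Si](C)(C)C(C)(C)C)ccc1O[Si](C)(C)C(C)(C)C
F13 | step 5 | (E)-1-(5-bromo-2-hydroxy-3-methoxyphenyl)-3-(4-hydroxy-3-methoxyphenyl)prop-2-en-1-one | COc1cc(/C=C/C(=O)c2cc(Br)cc(OC)c2O)ccc1O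
F14 | step 5 | racemic 6-bromo-2-(4-hydroxy-3-methoxyphenyl)-8-methoxychroman-4-one | COc1cc(C2CC(=O)c3cc(Br)cc(OC)c3O2)ccc1O
F15 | step 5 | racemic 6-bromo-8-methoxy-2-[3-methoxy-4-(pivaloyloxy)phenyl]chroman-4-one | Brc1cc(OC)c2c(c1)C(=O)CC(c1ccc(OC(=O)C(C)(C)C)c(OC)c1)O2
F16 | step 5 | (2R)-6-bromo-8-methoxy-2-[3-methoxy-4-(pivaloyloxy)phenyl]chroman-4-one | Brc1cc(OC)c2c(c1)C(=O)C[C@H](c1ccc(OC(=O)C(C)(C)C)c(OC)c1)O2
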